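The ring atoms are numbered C1 (methyl, Z-chlorovinyl), C2, C3 (Br, CH2Br), C4 (Cl), C5, C6 (Cl). The plan cuts the C1–C2 bond of the only ring, the cyclohexane. It exploits the fact that the C6 chloride stands beside quaternary C1 while C3, one methylene away, carries an exocyclic carbon. The precursor is an acyclic 2-methyl-2-alkyloxirane that already holds both secondary chlorides and ends in a 2-substituted allylsilane. With BF3·OEt2 the allylsilane terminus displaces the oxirane oxygen at the tertiary carbon with inversion. This single operation closes the ring, creates quaternary C1 next to the existing chloride, and unveils the C3 methylene and a C1 hydroxymethyl group for the endgame.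

Key step: step 10

Remark on the chemistry: in this numbering the target is 1S,3S,4R,6S with a Z alkene. In the chair that keeps both C–Cl bonds equatorial, the chlorovinyl group and the C3 bromine are axial on the same face, and the methyl and CH2Br groups are equatorial.

Step 1
Reactants: 1 (S)-alpha-hydroxy-gamma-butyrolactone
Product: 2 (3S)-3-(triethylsilyloxy)oxolan-2-one
Conditions: TESCl, imidazole, CH2Cl2, 0 °C to rt
Reagents that add atoms: chlorotriethylsilane CC[Si](Cl)(CC)CC
Why: Routine silyl ether formation at the only hydroxyl leaves the stereocentre untouched, and triethylsilyl is chosen because it survives the organocerium step yet later falls to an acid mild enough for an allylsilane.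

Step 2
Reactants: 2 (3S)-3-(triethylsilyloxy)oxolan-2-one; 3 (trimethylsilyl)methylmagnesium chloride
Product: 6 (3S)-3-(triethylsilyloxy)-4-[(trimethylsilyl)methyl]pent-4-en-1-ol, via organocerium reagent 4 (not isolated), via bis(silylmethyl) carbinol 5 (not isolated)
Conditions: CeCl3 (dried, 4 equiv), 3 (4 equiv), THF, −78 °C to rt; sat. NH4Cl; then SiO2, CH2Cl2, rt
Reagents that add atoms: (trimethylsilyl)methylmagnesium chloride C[Si](C)(C)C[Mg]Cl
Why: The weakly basic organocerium reagent adds twice to the lactone carbonyl without enolising the alpha-silyloxy centre, and the resulting beta-hydroxysilane undergoes acid-type Peterson elimination on silica gel to the 2-substituted allylsilane while the ring oxygen is released as the primary alcohol.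

Step 3
Reactants: 6 (3S)-3-(triethylsilyloxy)-4-[(trimethylsilyl)methyl]pent-4-en-1-ol; 7 ethyl 2-(triphenylphosphoranylidene)propanoate
Product: 9 ethyl (2E,5S)-2-methyl-5-(triethylsilyloxy)-6-[(trimethylsilyl)methyl]hepta-2,6-dienoate, via silyloxy aldehyde 8 (not isolated)
Conditions: Dess–Martin periodinane (1.1 equiv), NaHCO3, CH2Cl2, 0 °C to rt; then 7, rt
Reagents that add atoms: ethyl 2-(triphenylphosphoranylidene)propanoate CCOC(=O)C(C)=P(c1ccccc1)(c1ccccc1)c1ccccc1
Why: Dess–Martin oxidation followed in the same flask by a Wittig reaction avoids handling the elimination-prone beta-silyloxy aldehyde, and the stabilised alpha-branched ylide gives the trisubstituted enoate with the E preference typical of such ylides.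

Step 4
Reactants: 9 ethyl (2E,5S)-2-methyl-5-(triethylsilyloxy)-6-[(trimethylsilyl)methyl]hepta-2,6-dienoate
Product: 10 ethyl (2E,5S)-5-hydroxy-2-methyl-6-[(trimethylsilyl)methyl]hepta-2,6-dienoate
Conditions: PPTS (cat.), EtOH, 0 °C to rt
Reagents that add atoms: none
Why: Acid-catalysed ethanolysis cleaves the secondary triethylsilyl ether under conditions too weak to protodesilylate the allylsilane, and fluoride is avoided for the same reason.

Step 5
Reactants: 10 ethyl (2E,5S)-5-hydroxy-2-methyl-6-[(trimethylsilyl)methyl]hepta-2,6-dienoate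
Product: 11 ethyl (2E,5R)-5-chloro-2-methyl-6-[(trimethylsilyl)methyl]hepta-2,6-dienoate
Conditions: PPh3 (1.2 equiv), Cl3CC(O)CCl3, CH2Cl2, −20 to 0 °C
Reagents that add atoms: hexachloroacetone ClC(Cl)(Cl)C(=O)C(Cl)(Cl)Cl
Why: In this Appel-type deoxychlorination the alkoxyphosphonium salt is displaced by chloride in SN2 fashion within minutes at low temperature, a variant known to convert secondary allylic alcohols with inversion (5S to 5R, the future C4) and with little allylic transposition.

Step 6
Reactants: 11 ethyl (2E,5R)-5-chloro-2-methyl-6-[(trimethylsilyl)methyl]hepta-2,6-dienoate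
Product: 12 (2E,5R)-5-chloro-2-methyl-6-[(trimethylsilyl)methyl]hepta-2,6-dien-1-ol
Conditions: i-Bu2AlH (2.3 equiv), CH2Cl2, −78 °C; aq. potassium sodium tartrate
Reagents that add atoms: none
Why: i-Bu2AlH reduces the conjugated ester in 1,2 fashion to the allylic alcohol at low temperature without touching the alkyl chloride, the allylsilane or the E geometry.

Step 7
Reactants: 12 (2E,5R)-5-chloro-2-methyl-6-[(trimethylsilyl)methyl]hepta-2,6-dien-1-ol
Product: 13 (2R,3R,5R)-5-chloro-2,3-epoxy-2-methyl-6-[(trimethylsilyl)methyl]hept-6-en-1-ol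
Conditions: Ti(OiPr)4 (10 mol %), D-(−)-diethyl tartrate (12 mol %), t-BuOOH, 4 Å MS, CH2Cl2, −20 °C
Reagents that add atoms: tert-butyl hydroperoxide CC(C)(C)OO
Why: The Sharpless asymmetric epoxidation is directed by the allylic hydroxyl so the remote allylsilane alkene is ignored, and D-(−)-diethyl tartrate is the antipode that turns an E-2-methylalk-2-en-1-ol into the (2R,3R) epoxide, which sets the future C1 and C6 under reagent control.

Step 8
Reactants: 13 (2R,3R,5R)-5-chloro-2,3-epoxy-2-methyl-6-[(trimethylsilyl)methyl]hept-6-en-1-ol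
Product: 14 (2R,3S,5R)-3,5-dichloro-2-methyl-6-[(trimethylsilyl)methyl]hept-6-ene-1,2-diol
Conditions: Ti(OiPr)4 (1.5 equiv), Et2NH2Cl (2 equiv), CH2Cl2, 0 °C to rt; aq. tartaric acid
Reagents that add atoms: diethylammonium chloride CC[NH2+]CC.[Cl-]
Why: In this titanium-assisted opening of a 2,3-epoxy alcohol, binding of the epoxy alkoxide to Ti(OiPr)4 steers chloride to C3, the less hindered carbon remote from the carbinol, with SN2 inversion (future C6, now 3S), while the fully substituted C2 keeps its C–O bond and this weak Lewis acid does not trigger the allylsilane.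

Step 9
Reactants: 14 (2R,3S,5R)-3,5-dichloro-2-methyl-6-[(trimethylsilyl)methyl]hept-6-ene-1,2-diol
Product: 16 (2R)-2-{(1S,3R)-1,3-dichloro-4-[(trimethylsilyl)methyl]pent-4-en-1-yl}-2-methyloxirane, via primary mesylate 15 (not isolated)
Conditions: MsCl (1.05 equiv), Et3N, CH2Cl2, −20 °C; then MeOH, K2CO3, 0 °C
Reagents that add atoms: none
Why: The primary hydroxyl is mesylated selectively over the tertiary one and the tertiary alkoxide then closes by 3-exo-tet Williamson-type displacement of the far better primary leaving group rather than of the neighbouring secondary chloride, so the C–O bond at the tertiary centre and its configuration are retained.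

Step 10
Reactants: 16 (2R)-2-{(1S,3R)-1,3-dichloro-4-[(trimethylsilyl)methyl]pent-4-en-1-yl}-2-methyloxirane
Product: 17 [(1S,2S,4R)-2,4-dichloro-1-methyl-5-methylidenecyclohexyl]methanol
Conditions: BF3·OEt2 (1.1 equiv), 2,6-di-tert-butyl-4-methylpyridine (0.5 equiv), CH2Cl2 (0.01 M), −78 to −40 °C; sat. NaHCO3
Reagents that add atoms: none
Why: BF3 binds the oxirane oxygen and the terminal CH2 of the allylsilane (future C2) attacks the fully substituted oxirane carbon (C1) anti to the C–O bond, while the charge building at C3 is stabilised by the beta C–Si bond and is discharged by loss of the silyl group, which leaves the exocyclic methylene. The closest known reaction type is the Lewis acid-promoted intramolecular opening of epoxides by allylsilanes (epoxide-initiated, allylsilane-terminated cation–olefin cyclisation), established for tertiary epoxide carbons, so the chlorine on the neighbouring carbon is a new spectator and not a new reaction type. The cyclohexane closes 6-exo-tet with respect to the breaking C1–O bond and 6-endo-trig with respect to the allylsilane C=C, whereas attack at the oxirane CH2 would require a seven-membered ring. C1 is the only new stereocentre and is set by inversion of the (R)-oxirane carbon within a chair that keeps both C–Cl bonds equatorial, which places CH2OH axial and cis to the C6 chloride (1S). The step needs tertiary over primary attack and substitution faster than hydride shift: ring size and charge distribution secure the first, and the electron-withdrawing C6 chloride, which disfavours a free C1 cation, together with the strongly nucleophilic tethered allylsilane secures the second. The hindered pyridine removes adventitious acid so that protodesilylation does not compete.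

Step 11
Reactants: 17 [(1S,2S,4R)-2,4-dichloro-1-methyl-5-methylidenecyclohexyl]methanol
Product: 18 (1S,2S,4R)-2,4-dichloro-1-methyl-5-methylidenecyclohexane-1-carbaldehyde
Conditions: Dess–Martin periodinane, CH2Cl2, rt
Reagents that add atoms: none
Why: Dess–Martin oxidation handles hindered neopentyl alcohols under near-neutral conditions, and the aldehyde has no alpha-hydrogen so neither epimerisation nor E1cB loss of the beta-chloride can occur.

Step 12
Reactants: 18 (1S,2S,4R)-2,4-dichloro-1-methyl-5-methylidenecyclohexane-1-carbaldehyde; 19 (chloromethyl)triphenylphosphonium chloride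
Product: 21 (1S,2S,4R)-2,4-dichloro-1-[(Z)-2-chloroethenyl]-1-methyl-5-methylidenecyclohexane, via chloromethylene ylide 20 (not isolated)
Conditions: 19 (1.5 equiv), NaN(SiMe3)2 (1.4 equiv), THF, −78 °C; then 18, −78 to 0 °C
Reagents that add atoms: (chloromethyl)triphenylphosphonium chloride ClC[P+](c1ccccc1)(c1ccccc1)c1ccccc1.[Cl-]
Why: Wittig chloromethylenation with the ylide made lithium-free and with a slight deficit of base should pass through the kinetically preferred cis-oxaphosphetane, a preference reinforced by the alpha-quaternary aldehyde, to give mainly the Z-chloroalkene, any E isomer being removed by chromatography.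

Step 13
Reactants: 21 (1S,2S,4R)-2,4-dichloro-1-[(Z)-2-chloroethenyl]-1-methyl-5-methylidenecyclohexane
Product: 22 (1S,2R,4S,5S)-1-bromo-1-(bromomethyl)-2,4-dichloro-5-[(Z)-2-chloroethenyl]-5-methylcyclohexane
Conditions: Br2 (1.0 equiv), CH2Cl2, −78 to −40 °C, dark
Reagents that add atoms: bromine BrBr
Why: In this electrophilic anti addition the 1,1-disubstituted alkene is far more nucleophilic than the chlorine-bearing neopentyl alkene, the bromonium ion should form on the face remote from the axial chlorovinyl group, and bromide should open it at tertiary C3 along the axial line, which gives axial Br and equatorial CH2Br (ring C3 = S), also the less strained epimer.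

Compound list
1 | (S)-alpha-hydroxy-gamma-butyrolactone | O=C1OCC[C@@H]1O | starting material
2 | (3S)-3-(triethylsilyloxy)oxolan-2-one | O=C1OCC[C@@H]1O[Si](CC)(CC)CC | intermediate
3 | (trimethylsilyl)methylmagnesium chloride | C[Si](C)(C)C[Mg]Cl | starting material
4 | (trimethylsilyl)methylcerium dichloride | C[Si](C)(C)C[Ce](Cl)Cl | intermediate
5 | (3S)-3-(triethylsilyloxy)-5-(trimethylsilyl)-4-[(trimethylsilyl)methyl]pentane-1,4-diol | C[Si](C)(C)CC(O)(C[Si](C)(C)C)[C@@H](O[Si](CC)(CC)CC)CCO | intermediate
6 | (3S)-3-(triethylsilyloxy)-4-[(trimethylsilyl)methyl]pent-4-en-1-ol | C[Si](C)(C)CC(=C)[C@@H](O[Si](CC)(CC)CC)CCO | intermediate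
7 | ethyl 2-(triphenylphosphoranylidene)propanoate | CCOC(=O)C(C)=P(c1ccccc1)(c1ccccc1)c1ccccc1 | starting material
8 | (3S)-3-(triethylsilyloxy)-4-[(trimethylsilyl)methyl]pent-4-enal | C[Si](C)(C)CC(=C)[C@@H](O[Si](CC)(CC)CC)CC=O | intermediate
9 | ethyl (2E,5S)-2-methyl-5-(triethylsilyloxy)-6-[(trimethylsilyl)methyl]hepta-2,6-dienoate | C[Si](C)(C)CC(=C)[C@@H](O[Si](CC)(CC)CC)C/C=C(\C)C(=O)OCC | intermediate
10 | ethyl (2E,5S)-5-hydroxy-2-methyl-6-[(trimethylsilyl)methyl]hepta-2,6-dienoate | C[Si](C)(C)CC(=C)[C@@H](O)C/C=C(\C)C(=O)OCC | intermediate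
11 | ethyl (2E,5R)-5-chloro-2-methyl-6-[(trimethylsilyl)methyl]hepta-2,6-dienoate | C[Si](C)(C)CC(=C)[C@H](Cl)C/C=C(\C)C(=O)OCC | intermediate
12 | (2E,5R)-5-chloro-2-methyl-6-[(trimethylsilyl)methyl]hepta-2,6-dien-1-ol | C[Si](C)(C)CC(=C)[C@H](Cl)C/C=C(\C)CO | intermediate
13 | (2R,3R,5R)-5-chloro-2,3-epoxy-2-methyl-6-[(trimethylsilyl)methyl]hept-6-en-1-ol | C[Si](C)(C)CC(=C)[C@H](Cl)C[C@H]1O[C@]1(C)CO | intermediate
14 | (2R,3S,5R)-3,5-dichloro-2-methyl-6-[(trimethylsilyl)methyl]hept-6-ene-1,2-diol | C[Si](C)(C)CC(=C)[C@H](Cl)C[C@H](Cl)[C@](C)(O)CO | intermediate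
15 | (2R,3S,5R)-3,5-dichloro-2-hydroxy-2-methyl-6-[(trimethylsilyl)methyl]hept-6-en-1-yl methanesulfonate | C[Si](C)(C)CC(=C)[C@H](Cl)C[C@H](Cl)[C@](C)(O)COS(C)(=O)=O | intermediate
16 | (2R)-2-{(1S,3R)-1,3-dichloro-4-[(trimethylsilyl)methyl]pent-4-en-1-yl}-2-methyloxirane | C[Si](C)(C)CC(=C)[C@H](Cl)C[C@H](Cl)[C@@]1(C)CO1 | intermediate
17 | [(1S,2S,4R)-2,4-dichloro-1-methyl-5-methylidenecyclohexyl]methanol | C[C@@]1(CO)CC(=C)[C@H](Cl)C[C@@H]1Cl | intermediate
18 | (1S,2S,4R)-2,4-dichloro-1-methyl-5-methylidenecyclohexane-1-carbaldehyde | C[C@@]1(C=O)CC(=C)[C@H](Cl)C[C@@H]1Cl | intermediate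
19 | (chloromethyl)triphenylphosphonium chloride | ClC[P+](c1ccccc1)(c1ccccc1)c1ccccc1.[Cl-] | starting material
20 | (chloromethylidene)triphenylphosphorane | ClC=P(c1ccccc1)(c1ccccc1)c1ccccc1 | intermediate
21 | (1S,2S,4R)-2,4-dichloro-1-[(Z)-2-chloroethenyl]-1-methyl-5-methylidenecyclohexane | C[C@@]1(/C=C\Cl)CC(=C)[C@H](Cl)C[C@@H]1Cl | intermediate
22 | (1S,2R,4S,5S)-1-bromo-1-(bromomethyl)-2,4-dichloro-5-[(Z)-2-chloroethenyl]-5-methylcyclohexane (CNP0497262.2) | C[C@@]1(/C=C\Cl)C[C@@](Br)(CBr)[C@H](Cl)C[C@@H]1Cl | target

Total step count: 13. Longest linear sequence: 13 steps, from 1 to 22.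

Steps most likely to fail

**Step 10.**
- What may go wrong: the activated oxirane may undergo a 1,2-hydride shift to the aldehyde (Meinwald-type rearrangement) or capture fluoride. The C6 chlorine may participate and erode the inversion at C1, or the allylsilane may be protodesilylated before the ring closes.
- Fallback: it sets out from 13 and comes back at 17. The primary hydroxyl of 13 is silylated (TBDPSCl, imidazole) to the tert-butyldiphenylsilyl ether of the epoxy alcohol F1.
- BF3·OEt2 or Et2AlCl at −78 °C then triggers the long-established endo mode of epoxy-allylsilane cyclisation. The allylsilane opens the trisubstituted epoxide at the same tertiary carbon with the same inversion, which gives the silyl-protected cyclohexanol F2 with the C6 oxygen still in place.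
- The C6 hydroxyl is exchanged for chloride with inversion (PPh3, CCl4, warm MeCN) to give the silyl-protected dichloride F3, and HF·pyridine frees 17.
- The price is a substitution beside the quaternary carbon, which the main route avoids.

**Step 13.**
- What may go wrong: the face selectivity of bromonium formation may be poor. The bromonium ion may open at the CH2 terminus instead of at C3, which would reverse the outcome at C3. Bromine may also slowly add to the chlorovinyl group.
- Fallback: it sets out from 21 and comes back at 22. NBS in aqueous THF at 0 °C gives the tertiary bromohydrin F4 (axial C3 hydroxyl, equatorial CH2Br). At this stage regio- and stereoisomers can be separated and assigned.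
- Me3SiBr in CH2Cl2 at −20 to 0 °C then replaces the tertiary hydroxyl by bromide with net retention. The neighbouring bromine assists ionisation from the rear and re-forms only the bromonium ion on the face remote from the chlorovinyl group, which bromide opens at C3.

**Step 12.**
- What may go wrong: the Z/E selectivity may be low, addition to the hindered axial aldehyde may be sluggish, or base may remove HCl from the allylic chloride.
- Fallback: it sets out from 18 and comes back at 21. Stork–Zhao olefination ((iodomethyl)triphenylphosphonium iodide, NaN(SiMe3)2, THF–DMPU, −78 °C) is the halomethylenation with the most dependable Z preference, and it gives the Z-iodoalkene F5.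
- Iodine–magnesium exchange with i-PrMgCl·LiCl at −40 °C proceeds with retention of geometry and gives the Z-alkenylmagnesium chloride F6. Quenching with hexachloroethane delivers 21.

Further compounds
F1 | step 10 | tert-butyl{[(2R,3R)-3-{(2R)-2-chloro-3-[(trimethylsilyl)methyl]but-3-en-1-yl}-2-methyloxiran-2-yl]methoxy}diphenylsilane | C[Si](C)(C)CC(=C)[C@H](Cl)C[C@H]1O[C@]1(C)CO[Si](c2ccccc2)(c2ccccc2)C(C)(C)C
F2 | step 10 | (1R,2S,5R)-2-{[tert-butyl(diphenyl)silyl]oxymethyl}-5-chloro-2-methyl-4-methylidenecyclohexan-1-ol | C[C@@]1(CO[Si](c2ccccc2)(c2ccccc2)C(C)(C)C)CC(=C)[C@H](Cl)C[C@H]1O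
F3 | step 10 | tert-butyl{[(1S,2S,4R)-2,4-dichloro-1-methyl-5-methylidenecyclohexyl]methoxy}diphenylsilane | C[C@@]1(CO[Si](c2ccccc2)(c2ccccc2)C(C)(C)C)CC(=C)[C@H](Cl)C[C@@H]1Cl
F4 | step 13 | (1S,2R,4S,5S)-1-(bromomethyl)-2,4-dichloro-5-[(Z)-2-chloroethenyl]-5-methylcyclohexan-1-ol | C[C@@]1(/C=C\Cl)C[C@@](O)(CBr)[C@H](Cl)C[C@@H]1Cl
F5 | step 12 | (1S,2S,4R)-2,4-dichloro-1-[(Z)-2-iodoethenyl]-1-methyl-5-methylidenecyclohexane | C[C@@]1(/C=C\I)CC(=C)[C@H](Cl)C[C@@H]1Cl
F6 | step 12 | (Z)-2-[(1S,2S,4R)-2,4-dichloro-1-methyl-5-methylidenecyclohexyl]ethenylmagnesium chloride | C[C@@]1(/C=C\[Mg]Cl)CC(=C)[C@H](Cl)C[C@@H]1Cl
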